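**Plan**

Numbering: lactone ring O1, C2–C6; side chain C1′–C15′ counted from C6. Retrosynthetic cuts, in order: the ring alkene C3=C4 (ring-closing metathesis of an acrylate on O–C6); side-chain C5′–C6′ (aldol of a C4′ methyl ketone with decanal, C4′–OH by reduction); C6–C5 and C2′–C3′ (two allylations of propane-1,3-diol, which supplies C6, C1′, C2′).
Forward: double allylation gives the C2-symmetric diene diol. One iodoetherification closes a temporary oxane ring made of O(C2′), C2′, C1′, C6, C5 and C4, which tells apart the two hydroxyls and the two alkenes at once. Then acrylate on O–C6, Wacker oxidation to the C4′ ketone, aldol with decanal, syn reduction, zinc opening of the oxane, and metathesis to the dihydropyranone, the only ring of the target, which arises last.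
Feature used: the 1,3,5-oxygen pattern O–C2′ / O–C4′ / O–C6′. With C4′ as ketone, its methyl enolate is flanked by the C2′ oxygen; held as the ether oxygen of the oxane ring, that oxygen relays the C2′ configuration to C6′ (1,5). The C6′ hydroxyl then steers the reduction at C4′, and the same oxygen returns as the free C2′ hydroxyl when zinc opens the ring.
Stereochemistry: C6 and C2′ from the [Ir(cod)Cl]2/(S)-Cl,MeO-BIPHEP catalyst in step 1; C6′ from C2′ by 1,5-anti induction in the aldol; C4′ from C6′ by 1,3-syn boron-chelate reduction. The iodomethyl-bearing ring carbon is a temporary centre erased in step 7; no conventional protecting group is used.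

Key step: step 5

Remark 1: the (S)-antipode of the ligand is written on the assumption that it delivers the (4S,6S)-diol; if the sense of induction is the opposite one, the (R)-ligand is taken and nothing else changes.
Remark 2: the iodoetherification is expected to give mainly the all-cis oxane; the epimer at the iodomethyl-bearing carbon would run through steps 3–7 alike and converge at 14, so compounds 5–13 are drawn as the cis isomer.

Step 1
Reactants: 1 propane-1,3-diol; 2 allyl acetate (10 equiv)
Product: 4 (4S,6S)-nona-1,8-diene-4,6-diol, via (S)-hex-5-ene-1,3-diol 3 (not isolated)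
Conditions: [Ir(cod)Cl]2 (5 mol%), (S)-Cl,MeO-BIPHEP (10 mol%), 4-chloro-3-nitrobenzoic acid (20 mol%), Cs2CO3 (40 mol%), 1,4-dioxane, 90 °C
Reagents that add atoms: none
Why: Iridium-catalysed transfer-hydrogenative carbonyl allylation (Krische allylation) run in both directions: each primary alcohol terminus is dehydrogenated in turn to the aldehyde and allylated by the chiral allyliridium complex under catalyst control, so both carbinol centres (later C6 and C2′) should be set with the same sense, the minor sense being diverted into the separable meso diol.

Step 2
Reactants: 4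
Product: 5 (2S,4R,6S)-2-(iodomethyl)-6-(prop-2-en-1-yl)oxan-4-ol (all-cis)
Conditions: I2 (1.05 equiv), NaHCO3 (3 equiv), MeCN, −20 → 0 °C
Reagents that add atoms: iodine, [I][I]
Why: 6-exo-trig iodoetherification (halocyclisation): each hydroxyl can reach only the alkene of the other allyl group through a six-membered chair and the two modes are identical by C2 symmetry, so one ring closure should mark one oxygen as ring ether and one alkene as iodomethyl group; the new ring centre (expected cis, all substituents equatorial in the chair transition state) is temporary.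

Step 3
Reactants: 5
Product: 6 (2S,4R,6S)-2-(iodomethyl)-6-(prop-2-en-1-yl)oxan-4-yl prop-2-enoate
Conditions: acryloyl chloride (1.3 equiv), iPr2NEt (2 equiv), CH2Cl2, −20 → 0 °C
Reagents that add atoms: acryloyl chloride, C=CC(=O)Cl
Why: O-acylation of the only free (equatorial, secondary) hydroxyl, which is the later lactone oxygen on C6; no stereocentre is touched.

Step 4
Reactants: 6
Product: 7 (2S,4R,6R)-2-(iodomethyl)-6-(2-oxopropyl)oxan-4-yl prop-2-enoate
Conditions: PdCl2 (10 mol%), CuCl (30 mol%), O2 (1 atm), DMF/H2O 7:1, 25 °C
Reagents that add atoms: water, O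
Why: Tsuji–Wacker oxidation: Markovnikov hydroxypalladation of the only unconjugated terminal alkene by PdCl2 should give the methyl ketone, the electron-poor acrylate being inert under these conditions; no stereocentre is formed.

Step 5
Reactants: 7; 8 decanal (1.5 equiv)
Product: 11 (2R,4R,6S)-2-[(4R)-4-hydroxy-2-oxotridecyl]-6-(iodomethyl)oxan-4-yl prop-2-enoate, via dicyclohexylboron enolate 9 (not isolated), via dicyclohexylboron aldolate 10 (not isolated)
Conditions: (c-C6H11)2BCl (1.5 equiv), Et3N (1.8 equiv), Et2O, 0 °C; then 8, −78 → −20 °C; then MeOH, pH 7 buffer, 30% H2O2, 0 °C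
Reagents that add atoms: none
Why: Dicyclohexylboron chloride and triethylamine enolise 7 kinetically on the methyl side to the boron enolate 9, which adds to decanal through a cyclic six-membered boron-bound transition state to give aldolate 10 and, after buffered oxidative work-up, 11. The closest known reaction type is the 1,5-anti boron aldol reaction of β-alkoxy methyl ketones, including ketones whose β-oxygen is the ring oxygen of a tetrahydropyran. No ring is closed. The one new stereocentre (the carbinol carbon C6′ bearing the nonyl chain) is controlled by the ring carbon that carries the ring oxygen (C2′): in the boat-like transition state the electron-rich ether oxygen accepts a hydrogen bond from the formyl hydrogen of the aldehyde, and the aldehyde face that leads to the 1,5-anti (R) carbinol is attacked. The step needs regioselectivity (enolisation at CH3 and not at the ring-side CH2, which would open the ring by β-elimination; secured by the hindered boron chloride with a weak amine), chemoselectivity (acrylate and primary iodide should not react with a boron Lewis acid and triethylamine at low temperature; decanal meets only preformed enolate, so it does not self-condense) and facial selectivity (secured by the directing oxygen being a dialkyl ether and not a silyl ether or ester).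

Step 6
Reactants: 11
Product: 13 (2S,4R,6S)-2-[(2R,4R)-2,4-dihydroxytridecyl]-6-(iodomethyl)oxan-4-yl prop-2-enoate, via diethylboron chelate 12 (not isolated)
Conditions: Et2BOMe (1.2 equiv), THF/MeOH 4:1, −78 °C; NaBH4 (1.2 equiv), −78 °C; AcOH, then repeated evaporation from MeOH (boron leaves as Et2BOMe)
Reagents that add atoms: none
Why: Narasaka–Prasad reduction: the diethylboron chelate of the β-hydroxy ketone is held in a half-chair and should take hydride axially, so the C6′ oxygen sets the new C4′ carbinol 1,3-syn, while acrylate and primary iodide should be inert to borohydride at −78 °C.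

Step 7
Reactants: 13
Product: 14 (4S,6S,8R,10R)-6,8,10-trihydroxynonadec-1-en-4-yl prop-2-enoate
Conditions: Zn dust (activated, 10 equiv), AcOH (5 equiv), THF/EtOH 1:1, 25–40 °C
Reagents that add atoms: none
Why: Zinc-mediated reductive β-elimination of a β-alkoxy iodide (Boord-type fragmentation, as in the Bernet–Vasella reaction): insertion of zinc into the C–I bond and loss of the ring oxygen as alkoxide should restore the terminal alkene and free the C2′ hydroxyl, erasing the temporary centre, while the acidic medium protonates the alkoxide at once to hold back acyl migration.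

Step 8
Reactants: 14
Product: 15 (6S)-6-[(2S,4R,6R)-2,4,6-trihydroxypentadecyl]-5,6-dihydro-2H-pyran-2-one
Conditions: second-generation Grubbs catalyst RuCl2(=CHPh)(PCy3)(H2IMes) (5 mol%), CH2Cl2 (0.003 M), 40 °C
Reagents that add atoms: none
Why: Ring-closing olefin metathesis of the acrylate onto its homoallylic alkene should close the six-membered α,β-unsaturated lactone with loss of ethylene; the cis ring alkene follows from ring size, free hydroxyls are tolerated and no stereocentre is affected.

**Compound list**

1 | propane-1,3-diol | OCCCO | starting material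
2 | allyl acetate (prop-2-en-1-yl acetate) | C=CCOC(C)=O | starting material
3 | (S)-hex-5-ene-1,3-diol, mono-allylation product, not isolated | C=CC[C@H](O)CCO | intermediate
4 | (4S,6S)-nona-1,8-diene-4,6-diol | C=CC[C@H](O)C[C@@H](O)CC=C | intermediate
5 | (2S,4R,6S)-2-(iodomethyl)-6-(prop-2-en-1-yl)oxan-4-ol, all-cis | C=CC[C@H]1C[C@@H](O)C[C@@H](CI)O1 | intermediate
6 | (2S,4R,6S)-2-(iodomethyl)-6-(prop-2-en-1-yl)oxan-4-yl prop-2-enoate | C=CC[C@H]1C[C@@H](OC(=O)C=C)C[C@@H](CI)O1 | intermediate
7 | (2S,4R,6R)-2-(iodomethyl)-6-(2-oxopropyl)oxan-4-yl prop-2-enoate | CC(=O)C[C@H]1C[C@@H](OC(=O)C=C)C[C@@H](CI)O1 | intermediate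
8 | decanal | CCCCCCCCCC=O | starting material
9 | dicyclohexylboron enolate of 7 (enol borinate on the methyl side), not isolated | C=C(OB(C2CCCCC2)C2CCCCC2)C[C@H]1C[C@@H](OC(=O)C=C)C[C@@H](CI)O1 | intermediate
10 | dicyclohexylboron aldolate (O-dicyclohexylborinate of 11), not isolated | CCCCCCCCC[C@@H](OB(C2CCCCC2)C2CCCCC2)CC(=O)C[C@H]1C[C@@H](OC(=O)C=C)C[C@@H](CI)O1 | intermediate
11 | (2R,4R,6S)-2-[(4R)-4-hydroxy-2-oxotridecyl]-6-(iodomethyl)oxan-4-yl prop-2-enoate | CCCCCCCCC[C@@H](O)CC(=O)C[C@H]1C[C@@H](OC(=O)C=C)C[C@@H](CI)O1 | intermediate
12 | diethylboron chelate (O-diethylborinate of 11, boron also bound to the ketone oxygen), not isolated | CCCCCCCCC[C@@H](OB(CC)CC)CC(=O)C[C@H]1C[C@@H](OC(=O)C=C)C[C@@H](CI)O1 | intermediate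
13 | (2S,4R,6S)-2-[(2R,4R)-2,4-dihydroxytridecyl]-6-(iodomethyl)oxan-4-yl prop-2-enoate | CCCCCCCCC[C@@H](O)C[C@@H](O)C[C@H]1C[C@@H](OC(=O)C=C)C[C@@H](CI)O1 | intermediate
14 | (4S,6S,8R,10R)-6,8,10-trihydroxynonadec-1-en-4-yl prop-2-enoate | CCCCCCCCC[C@@H](O)C[C@@H](O)C[C@H](O)C[C@@H](OC(=O)C=C)CC=C | intermediate
15 | (6S)-6-[(2S,4R,6R)-2,4,6-trihydroxypentadecyl]-5,6-dihydro-2H-pyran-2-one | CCCCCCCCC[C@@H](O)C[C@@H](O)C[C@H](O)C[C@@H]1CC=CC(=O)O1 | target

Total step count: 8.
Longest linear sequence: 8 steps, from propane-1,3-diol 1 to 15; allyl acetate 2 and decanal 8 enter as bought.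

**Steps most likely to fail**

Step 7. The hydroxyl released on C2′ lies 1,3 to the acrylate and may take over the acyl group (O→O acyl shift), and zinc may reduce or oligomerise the acrylate before the fragmentation is complete. The fallback runs the endgame with the hydroxyls capped. It sets out from 13, whose two free hydroxyls are silylated (Me3SiCl, imidazole, CH2Cl2) to the bis(trimethylsilyl) ether of 13 F1. The ring is then opened with Zn dust in THF in the presence of Me3SiCl, so that the zinc alkoxide is silylated as it forms, giving the tris(trimethylsilyl) ether of 14 F2. Ring-closing metathesis with the same ruthenium catalyst would give the tris(trimethylsilyl) ether of 15 F3, and citric acid in methanol would remove the silyl groups, coming back to the route at 15.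

Step 4. The primary iodide may be lost under the palladium/copper chloride system, by exchange for chloride or by insertion of the zerovalent palladium formed in each turnover. Part of the alkene may also be oxidised at the terminal carbon under the influence of the ring oxygen. The fallback builds the ketone without palladium. It sets out from 6: ozonolysis of the electron-rich terminal alkene (O3, CH2Cl2, −78 °C, Sudan red 7B as end-point indicator so that the acrylate is spared, then PPh3) would give the aldehyde (2S,4R,6R)-2-(iodomethyl)-6-(2-oxoethyl)oxan-4-yl prop-2-enoate F4. MeTi(OiPr)3, which adds to aldehydes but not to esters, would give the secondary alcohol (2S,4R,6S)-2-(2-hydroxypropyl)-6-(iodomethyl)oxan-4-yl prop-2-enoate F5 as both carbinol epimers. Dess–Martin periodinane would oxidise both epimers to the ketone, coming back to the route at 7.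

Step 2. Once the first ring is closed, the minor ring epimer in particular can place the remaining hydroxyl and the remaining allyl group diaxial, so a second iodoetherification to a bridged bis(iodomethyl) dioxabicyclononane may compete; ring closure onto the near alkene to a five-membered ring is also conceivable. The fallback tells the two hydroxyls apart before any ring is closed. It sets out from 4, which is mono-acylated with acryloyl chloride (1 equiv) and 2,4,6-collidine at −78 °C; C2 symmetry allows only one mono-ester, (4S,6S)-6-hydroxynona-1,8-dien-4-yl prop-2-enoate F6, and unreacted diol is recycled. Iodoetherification of F6 (I2, NaHCO3, MeCN), in which only one hydroxyl is left and only one ring can close, comes back to the route at 6.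

**Further compounds**

F1 | step 7 | bis(trimethylsilyl) ether of 13 (both chain hydroxyls silylated) | CCCCCCCCC[C@@H](O[Si](C)(C)C)C[C@@H](O[Si](C)(C)C)C[C@H]1C[C@@H](OC(=O)C=C)C[C@@H](CI)O1
F2 | step 7 | tris(trimethylsilyl) ether of 14 | CCCCCCCCC[C@@H](O[Si](C)(C)C)C[C@@H](O[Si](C)(C)C)C[C@H](O[Si](C)(C)C)C[C@@H](OC(=O)C=C)CC=C
F3 | step 7 | tris(trimethylsilyl) ether of 15 | CCCCCCCCC[C@@H](O[Si](C)(C)C)C[C@@H](O[Si](C)(C)C)C[C@H](O[Si](C)(C)C)C[C@@H]1CC=CC(=O)O1
F4 | step 4 | (2S,4R,6R)-2-(iodomethyl)-6-(2-oxoethyl)oxan-4-yl prop-2-enoate | O=CC[C@H]1C[C@@H](OC(=O)C=C)C[C@@H](CI)O1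
F5 | step 4 | (2S,4R,6S)-2-(2-hydroxypropyl)-6-(iodomethyl)oxan-4-yl prop-2-enoate, both carbinol epimers | CC(O)C[C@H]1C[C@@H](OC(=O)C=C)C[C@@H](CI)O1
F6 | step 2 | (4S,6S)-6-hydroxynona-1,8-dien-4-yl prop-2-enoate | C=CC[C@H](O)C[C@@H](OC(=O)C=C)CC=C
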